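## Retrosynthetic overview

1. Target ⇒ 10β,20β-epoxide of the C10=C20 dienone. SmI2 opening at C10 installs the β C20–OH and H-10 last, because a carbon nucleophile can reach the C20 ketone only from the β face, which gives the wrong C20 epimer.
2. Dienone ⇒ seven-membered ketone by intramolecular acylation of a 3-lithiofuran on the C16 ester, then dehydration. Ring B ⇒ key C10–C20 bond by SmI2 reductive coupling of the C20 ketone with the δ-carbon of a dienyl lactone (two electrophilic carbons joined through a reduced, carbanion-like δ-carbon).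
3. Dienyl lactone ⇒ aldol condensation of a spirolactone with a bromofuryl acrolein. Spirolactone ⇒ ring A ketone by two bromoacetate alkylations and a formaldehyde aldol.
4. Ring A ⇒ Cu-catalysed asymmetric conjugate methylation of benzoquinone monoketal (sets C19; all other centres are relayed from it).
5. Ring order: A → spiro-butenolide → B (key step) → seven-membered ring (furan brought in intact) → epoxide/OH, with the C1 ketone converted to the axial acetate.

Carbon labels used below (target skeleton): C1 CH–OAc; C2 CH2; C3 quaternary carbon bearing the lactone CH2 (C4) and the butenolide carbon C7; C6 lactone C=O; C8 =CH; C9 CH2; C10 furfuryl CH; C11 furan carbon on C10; C15 furan carbon on the ketone C16; C17 CH2; C18 quaternary C–CH3; C19 CH–CH3; C20 C–OH. Ring A = C1-C2-C3-C20-C18-C19; ring B = C3-C7-C8-C9-C10-C20; α = the face of ring A that carries the C18 methyl.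

Assumption: all numbered starting materials are commercial (formaldehyde from cracked paraformaldehyde, dimethyldioxirane as its usual acetone solution). The ligand enantiomer in step 1 is the one that gives the 5S product; the sense of induction is not verified here.

## Route

Step 1
Reactants: 1 4,4-dimethoxycyclohexa-2,5-dien-1-one; 2 dimethylzinc; 3 iodomethane
Product: 5 (5S,6S)-4,4-dimethoxy-5,6-dimethylcyclohex-2-en-1-one, via zinc enolate 4 (not isolated)
Conditions: Cu(OTf)2 (2 mol %), (R,S,S)-BINOL bis(1-phenylethyl)phosphoramidite (4 mol %), toluene, −25 °C; then MeI, HMPA, 0 °C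
Reagents that add atoms: dimethylzinc, C[Zn]C; iodomethane, CI
Why: Cu-catalysed asymmetric conjugate addition (Feringa type) desymmetrises the monoketal so that the ligand sets C19, and the zinc enolate is C-methylated in situ at C18 (tandem conjugate addition–enolate alkylation; the C18 configuration is irrelevant because C18 is re-enolised in step 2).

Step 2
Reactants: 5 (5S,6S)-4,4-dimethoxy-5,6-dimethylcyclohex-2-en-1-one; 6 methyl bromoacetate
Product: 8 methyl 2-[(1S,6S)-5,5-dimethoxy-1,6-dimethyl-2-oxocyclohex-3-en-1-yl]acetate, via lithium dienolate 7 (not isolated)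
Conditions: LiN(i-Pr)2, THF, −78 °C; then 6, −78 to −20 °C
Reagents that add atoms: methyl bromoacetate, COC(=O)CBr
Why: Kinetic α'-deprotonation gives the cross-conjugated dienolate and SN2 alkylation by the α-bromo ester occurs anti to the adjacent C19 methyl, setting the C18 quaternary centre with the acetate arm trans to the C19 methyl (substrate-controlled enolate alkylation).

Step 3
Reactants: 8 methyl 2-[(1S,6S)-5,5-dimethoxy-1,6-dimethyl-2-oxocyclohex-3-en-1-yl]acetate; 6 methyl bromoacetate
Product: 10 dimethyl 2,2'-[(1S,6S)-5,5-dimethoxy-1,6-dimethyl-2-oxocyclohexane-1,3-diyl]diacetate (C3 epimers), via lithium enolate 9 (not isolated)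
Conditions: LiBH(s-Bu)3, THF, −78 °C; then 6, HMPA, −78 to 0 °C
Reagents that add atoms: methyl bromoacetate, COC(=O)CBr
Why: The hindered hydride adds 1,4 to the β-unsubstituted enone (the carbonyl is shielded by the quaternary C18) and the regiodefined enolate is trapped by the bromo ester (reductive alkylation); the C3 configuration is fixed only in step 4.

Step 4
Reactants: 10 dimethyl 2,2'-[(1S,6S)-5,5-dimethoxy-1,6-dimethyl-2-oxocyclohexane-1,3-diyl]diacetate; 11 formaldehyde
Product: 14 methyl 2-[(5S,7S,8S)-9,9-dimethoxy-7,8-dimethyl-3,6-dioxo-2-oxaspiro[4.5]decan-7-yl]acetate, via lithium enolate 12 (not isolated), via lithium alkoxide 13 (not isolated)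
Conditions: LiN(i-Pr)2, THF, −78 °C; then CH2O (gas), −78 to 0 °C
Reagents that add atoms: formaldehyde, C=O
Why: C3 is the only enolisable ketone position, and the tetrasubstituted enolate adds to formaldehyde from the α face (syn to the small axial C18 methyl, anti to the larger acetate arm on C18), after which the alkoxide closes the γ-lactone on the geminal ester (aldol addition–lactonisation) and so fixes the C3 quaternary centre.

Step 5
Reactants: 15 3-bromofuran-2-carbaldehyde; 16 (triphenylphosphoranylidene)acetaldehyde
Product: 17 (2E)-3-(3-bromofuran-2-yl)prop-2-enal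
Conditions: toluene, 60 °C
Reagents that add atoms: (triphenylphosphoranylidene)acetaldehyde, O=CC=P(c1ccccc1)(c1ccccc1)c1ccccc1
Why: Wittig olefination with the stabilised formyl ylide gives the E-enal selectively.

Step 6
Reactants: 14 methyl 2-[(5S,7S,8S)-9,9-dimethoxy-7,8-dimethyl-3,6-dioxo-2-oxaspiro[4.5]decan-7-yl]acetate; 17 (2E)-3-(3-bromofuran-2-yl)prop-2-enal
Product: 21 methyl 2-[(4E,5S,7S,8S)-4-[(2E)-3-(3-bromofuran-2-yl)prop-2-en-1-ylidene]-9,9-dimethoxy-7,8-dimethyl-3,6-dioxo-2-oxaspiro[4.5]decan-7-yl]acetate, via lactone enolate 18 (not isolated), via lithium aldolate 19 (not isolated), via allylic mesylate 20 (not isolated)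
Conditions: LiN(i-Pr)2, THF, −78 °C; 17; then MsCl, −78 to 0 °C; then DBU, rt
Reagents that add atoms: (2E)-3-(3-bromofuran-2-yl)prop-2-enal, O=C/C=C/c1occc1Br
Why: The lactone α-CH2 is the most acidic C–H (the ketone has no α-hydrogen), its enolate adds 1,2 to the enal, and mesylation followed by E1cB elimination gives the conjugated dienyl lactone (aldol condensation); the alkene geometry is lost again in step 7.

Step 7
Reactants: 21 methyl 2-[(4E,5S,7S,8S)-4-[(2E)-3-(3-bromofuran-2-yl)prop-2-en-1-ylidene]-9,9-dimethoxy-7,8-dimethyl-3,6-dioxo-2-oxaspiro[4.5]decan-7-yl]acetate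
Product: 22 ring-B carbinol (ring A–ring B–butenolide tricycle; 20α-OH and 10α-bromofuryl; C1 dimethyl ketal; C16 methyl ester)
Conditions: SmI2 (2.5 equiv), t-BuOH (2 equiv), THF, −78 to −20 °C; aq. NH4Cl
Reagents that add atoms: none
Why: Proposed new method: SmI2 puts two electrons into the extended dienyl lactone (or into the ketone, both paths converge), so the normally electrophilic δ-carbon C10 becomes a carbon nucleophile that adds to the normally electrophilic C20 ketone in a six-membered closure from the open β face (the spiro centre is expected to hold C10 over that face), and t-BuOH protonates the samarium alkoxide/dienolate; the closest known reaction type is the SmI2 ketone–enoate (ketyl–olefin) reductive cyclisation, used here in its vinylogous 1,6-mode; the β-face attack gives the diastereomer shown, C10 and C20 are corrected in steps 8, 11 and 12, and any deconjugated butenolide isomer converges in step 8.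

Step 8
Reactants: 22 ring-B carbinol; 23 water
Product: 26 pentacyclic dienone ketone (C10=C20 alkene; seven-membered furyl ketone; C1 ketone), via trilithio species 24 (not isolated), via hydroxy ketone 25 (not isolated)
Conditions: LiN(SiMe3)2 (2.1 equiv), THF, −78 °C; t-BuLi (2.1 equiv), −78 to −40 °C; then 2 M HCl, THF, 40 °C
Reagents that add atoms: water, O
Why: With the alcohol and butenolide masked as alkoxide and dienolate, Br–Li exchange gives a 3-furyllithium that acylates intramolecularly on the methyl ester (Parham cyclisation) to close the seven-membered ketone, and the acidic work-up dehydrates the vinylogous aldol to the conjugated C10=C20 dienone (aldol-condensation-type elimination, which erases the provisional C10 and C20 centres) and hydrolyses the dimethyl ketal.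

Step 9
Reactants: 26 pentacyclic dienone ketone
Product: 27 pentacyclic dienone 1α-alcohol (1R)
Conditions: NaBH4, MeOH/CH2Cl2, −40 °C
Reagents that add atoms: none
Why: NaBH4 reduces the saturated C1 ketone much faster than the doubly vinylogous furyl ketone or the lactone, and hydride arrives from the β face because the α face is blocked by the syn-axial C18 methyl and C4 methylene, giving the axial α alcohol (diastereoselective hydride reduction).

Step 10
Reactants: 27 pentacyclic dienone 1α-alcohol; 28 acetic anhydride
Product: 29 pentacyclic dienone 1α-acetate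
Conditions: Ac2O, DMAP, Et3N, CH2Cl2, 40 °C
Reagents that add atoms: acetic anhydride, CC(=O)OC(C)=O
Why: DMAP-catalysed acylation of the only hydroxyl (Steglich-type acetylation) is done before the tertiary alcohol exists, so the forcing conditions needed for this hindered axial alcohol do no harm.

Step 11
Reactants: 29 pentacyclic dienone 1α-acetate; 30 dimethyldioxirane
Product: 31 10β,20β-epoxide
Conditions: DMDO, acetone, 0 °C
Reagents that add atoms: dimethyldioxirane, CC1(C)OO1
Why: The tetrasubstituted C10=C20 alkene is the most electron-rich π bond (butenolide alkene and 3-acylfuran are deactivated) and is epoxidised from the β face because the α face is blocked by the C18 methyl and the C4 methylene flanking C20 (electrophilic epoxidation), which sets the C20–O bond.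

Step 12
Reactants: 31 10β,20β-epoxide
Product: 32 CNP0329797.2
Conditions: SmI2 (2.2 equiv), THF/MeOH (10:1), −78 °C; aq. NH4Cl
Reagents that add atoms: none
Why: SmI2 reduces the furyl ketone and cleaves the C10–O bond of the vinylogous α,β-epoxy ketone (SmI2 reductive epoxide opening, as for γ,δ-epoxy enones), leaving the β C20–OH and an extended enolate that is protonated at C10 to restore the furan and give the trans-fused (10R) isomer with equatorial furan, which should be the thermodynamic one because H-10 stays exchangeable through the acylfuran.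

## Compound list

1 | 4,4-dimethoxycyclohexa-2,5-dien-1-one | COC1(OC)C=CC(=O)C=C1 | starting material
2 | dimethylzinc | C[Zn]C | starting material
3 | iodomethane | CI | starting material
4 | methylzinc (3S)-4,4-dimethoxy-3-methylcyclohexa-1,5-dien-1-olate (zinc enolate) | COC1(OC)C=CC(O[Zn]C)=C[C@@H]1C | intermediate
5 | (5S,6S)-4,4-dimethoxy-5,6-dimethylcyclohex-2-en-1-one | COC1(OC)C=CC(=O)[C@@H](C)[C@@H]1C | intermediate
6 | methyl bromoacetate | COC(=O)CBr | starting material
7 | lithium (3S)-4,4-dimethoxy-2,3-dimethylcyclohexa-1,5-dien-1-olate (lithium dienolate) | COC1(OC)C=CC(O[Li])=C(C)[C@@H]1C | intermediate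
8 | methyl 2-[(1S,6S)-5,5-dimethoxy-1,6-dimethyl-2-oxocyclohex-3-en-1-yl]acetate | COC1(OC)C=CC(=O)[C@@](C)(CC(=O)OC)[C@@H]1C | intermediate
9 | lithium enolate of the 1,4-reduced ketone (C3=C20–OLi) | COC1(OC)CC=C(O[Li])[C@@](C)(CC(=O)OC)[C@@H]1C | intermediate
10 | dimethyl 2,2'-[(1S,6S)-5,5-dimethoxy-1,6-dimethyl-2-oxocyclohexane-1,3-diyl]diacetate (mixture of C3 epimers) | COC1(OC)CC(CC(=O)OC)C(=O)[C@@](C)(CC(=O)OC)[C@@H]1C | intermediate
11 | formaldehyde | C=O | starting material
12 | lithium enolate of 10 (tetrasubstituted, C3=C20–OLi) | COC1(OC)CC(CC(=O)OC)=C(O[Li])[C@@](C)(CC(=O)OC)[C@@H]1C | intermediate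
13 | lithium alkoxide of the C3 hydroxymethyl adduct (CH2OLi α, CH2CO2Me β) | COC1(OC)C[C@@](CO[Li])(CC(=O)OC)C(=O)[C@@](C)(CC(=O)OC)[C@@H]1C | intermediate
14 | methyl 2-[(5S,7S,8S)-9,9-dimethoxy-7,8-dimethyl-3,6-dioxo-2-oxaspiro[4.5]decan-7-yl]acetate | COC1(OC)C[C@]2(COC(=O)C2)C(=O)[C@@](C)(CC(=O)OC)[C@@H]1C | intermediate
15 | 3-bromofuran-2-carbaldehyde | O=Cc1occc1Br | starting material
16 | (triphenylphosphoranylidene)acetaldehyde | O=CC=P(c1ccccc1)(c1ccccc1)c1ccccc1 | starting material
17 | (2E)-3-(3-bromofuran-2-yl)prop-2-enal | O=C/C=C/c1occc1Br | intermediate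
18 | lithium enolate of spirolactone 14 | COC1(OC)C[C@]2(COC(O[Li])=C2)C(=O)[C@@](C)(CC(=O)OC)[C@@H]1C | intermediate
19 | lithium aldolate of 14 and 17 (C7, C8 unassigned) | COC1(OC)C[C@]2(COC(=O)C2C(O[Li])/C=C/c2occc2Br)C(=O)[C@@](C)(CC(=O)OC)[C@@H]1C | intermediate
20 | allylic mesylate of the aldol adduct | COC1(OC)C[C@]2(COC(=O)C2C(OS(C)(=O)=O)/C=C/c2occc2Br)C(=O)[C@@](C)(CC(=O)OC)[C@@H]1C | intermediate
21 | methyl 2-[(4E,5S,7S,8S)-4-[(2E)-3-(3-bromofuran-2-yl)prop-2-en-1-ylidene]-9,9-dimethoxy-7,8-dimethyl-3,6-dioxo-2-oxaspiro[4.5]decan-7-yl]acetate | COC1(OC)C[C@]2(COC(=O)/C2=C/C=C/c2occc2Br)C(=O)[C@@](C)(CC(=O)OC)[C@@H]1C | intermediate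
22 | ring-B carbinol (ring A–ring B–butenolide tricycle; 20α-OH, 10α-(3-bromofuran-2-yl), H-10 β; C1 dimethyl ketal; C17–CO2Me) | COC1(OC)C[C@@]23COC(=O)C2=CC[C@H](c2occc2Br)[C@@]3(O)[C@@](C)(CC(=O)OC)[C@@H]1C | intermediate
23 | water | O | starting material
24 | trilithio species (C20–OLi, lactone dienolate, 3-lithiofuran) | COC1(OC)C[C@@]23COC(O[Li])=C2C=C[C@H](c2occc2[Li])[C@@]3(O[Li])[C@@](C)(CC(=O)OC)[C@@H]1C | intermediate
25 | pentacyclic hydroxy ketone, C1 dimethyl ketal (C10 and C20 both epimeric to the target) | COC1(OC)C[C@@]23COC(=O)C2=CC[C@@H]2c4occc4C(=O)C[C@@](C)([C@@H]1C)[C@]23O | intermediate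
26 | pentacyclic dienone ketone (C10=C20, C7=C8, C16 ketone, C1 ketone) | O=C1C[C@@]23COC(=O)C2=CCC2=C3[C@@](C)(CC(=O)c3ccoc23)[C@@H]1C | intermediate
27 | pentacyclic dienone 1α-alcohol (1R) | O[C@@H]1C[C@@]23COC(=O)C2=CCC2=C3[C@@](C)(CC(=O)c3ccoc23)[C@@H]1C | intermediate
28 | acetic anhydride | CC(=O)OC(C)=O | starting material
29 | pentacyclic dienone 1α-acetate | CC(=O)O[C@@H]1C[C@@]23COC(=O)C2=CCC2=C3[C@@](C)(CC(=O)c3ccoc23)[C@@H]1C | intermediate
30 | dimethyldioxirane | CC1(C)OO1 | starting material
31 | 10β,20β-epoxide of 29 | CC(=O)O[C@@H]1C[C@@]23COC(=O)C2=CC[C@@]2(O4)[C@]34[C@@](C)(CC(=O)c3ccoc23)[C@@H]1C | intermediate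
32 | CNP0329797.2 | CC(=O)O[C@@H]1C[C@@]23COC(=O)C2=CC[C@H]2c4occc4C(=O)C[C@@](C)([C@@H]1C)[C@@]23O | target

## Step count and risks

Total: 12 steps. Longest linear sequence: 11 steps (steps 1–4 and 6–12); step 5 makes the side fragment.

**Step 7 (key reductive cyclisation).** Risks are loss of the furan bromide from the reduced π system, plain reduction of the dienyl lactone, and failure of the δ-carbon to add to the doubly neopentyl ketone. The fallback makes the C10–C20 bond by aldol condensation and builds the furan last. It sets out from 14: aldol condensation with 4-oxopentanal under the step 6 protocol gives the keto alkylidene lactone F3. KOt-Bu in t-BuOH/THF then closes ring B by intramolecular aldol condensation of the ketone α-CH2 (C10) onto the C20 ketone to give the acetyl diene F4. On warming with excess base, the acetyl methyl is acylated by the C16 ester to give the cycloheptene-1,3-dione F5. Feist–Benary annulation with chloroacetaldehyde (NaHCO3, then aqueous HCl, which also cleaves the ketal) closes the furan through the C11 enol oxygen and comes back to the route at 26.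

**Step 8 (Parham cyclisation).** Risks are quenching of the furyllithium by acidic C–H bonds, attack at the wrong carbonyl, and an unfavourable geometry for the seven-membered closure. The fallback drops the bromine and closes the ring by Friedel–Crafts acylation after the tertiary alcohol has been removed. It sets out from 14: aldol condensation with commercial (2E)-3-(furan-2-yl)prop-2-enal (step 6 protocol) gives the dienyl lactone F6, and SmI2 cyclisation as in step 7 gives the furyl carbinol F7. TsOH in wet acetone dehydrates the alcohol and cleaves the ketal to the diene keto ester F8, and LiOH (with re-lactonisation on acidification) gives the diene keto acid F9. Treatment with (COCl)2 and then SnCl4 at −78 °C acylates furan C3 and comes back to the route at 26.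

**Step 4 (face of the aldol at C3).** If formaldehyde enters mainly from the β face, the C3 epimer of 14 results. The fallback introduces the two C3 substituents in the opposite order, so the same facial bias then gives the right centre. It sets out from 8: 1,4-reduction with LiBH(s-Bu)3 and trapping of the enolate with benzyl chloromethyl ether gives the benzyloxymethyl ketone F1. LiN(i-Pr)2 and methyl bromoacetate alkylate the C3 enolate to the quaternary diester F2. Hydrogenolysis (H2, Pd/C) frees the primary alcohol, which lactonises onto the geminal ester and comes back to the route at 14.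

Further compounds

F1 | step 4 | methyl 2-[(1S,6S)-3-(benzyloxymethyl)-5,5-dimethoxy-1,6-dimethyl-2-oxocyclohexyl]acetate (C3 epimers) | COC1(OC)CC(COCc2ccccc2)C(=O)[C@@](C)(CC(=O)OC)[C@@H]1C
F2 | step 4 | dimethyl 2,2'-[3-(benzyloxymethyl)-5,5-dimethoxy-1,6-dimethyl-2-oxocyclohexane-1,3-diyl]diacetate (CH2OBn α, C3 acetate arm β) | COC1(OC)C[C@@](COCc2ccccc2)(CC(=O)OC)C(=O)[C@@](C)(CC(=O)OC)[C@@H]1C
F3 | step 7 | keto alkylidene lactone (spirolactone 14 carrying an (E)-4-oxopentylidene group on C7) | COC1(OC)C[C@]2(COC(=O)/C2=C/CCC(C)=O)C(=O)[C@@](C)(CC(=O)OC)[C@@H]1C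
F4 | step 7 | acetyl diene (ring B closed, C10=C20, acetyl on C10, C1 ketal, C17–CO2Me) | COC1(OC)C[C@@]23COC(=O)C2=CCC(C(C)=O)=C3[C@@](C)(CC(=O)OC)[C@@H]1C
F5 | step 7 | cycloheptene-1,3-dione (C11 and C16 ketones, C10=C20, C1 ketal) | COC1(OC)C[C@@]23COC(=O)C2=CCC2=C3[C@@](C)(CC(=O)CC2=O)[C@@H]1C
F6 | step 8 | debromo dienyl lactone (21 with furan-2-yl in place of 3-bromofuran-2-yl) | COC1(OC)C[C@]2(COC(=O)/C2=C/C=C/c2ccco2)C(=O)[C@@](C)(CC(=O)OC)[C@@H]1C
F7 | step 8 | furyl carbinol (22 without bromine) | COC1(OC)C[C@@]23COC(=O)C2=CC[C@H](c2ccco2)[C@@]3(O)[C@@](C)(CC(=O)OC)[C@@H]1C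
F8 | step 8 | diene keto ester (C10=C20, 10-(furan-2-yl), C1 ketone, C17–CO2Me) | O=C1C[C@@]23COC(=O)C2=CCC(c2ccco2)=C3[C@@](C)(CC(=O)OC)[C@@H]1C
F9 | step 8 | diene keto acid (F8 with C17–CO2H) | O=C1C[C@@]23COC(=O)C2=CCC(c2ccco2)=C3[C@@](C)(CC(=O)O)[C@@H]1C
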